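**Strategy.** The route rests on growing the phenol ring on the quaternary cyclopentane carbon C1 instead of attaching it. In the benzene ring, the carbon bonded to C1 and its hydroxylated neighbour are the two carbons of an ethynyl group. The other four ring carbons, the para methyl and the phenolic oxygen come from 3‑methylfuran. One gold‑catalysed furan–alkyne benzannulation forms two arene C–C bonds and the C–O bond. Its precursor, (2R,3R)‑3‑ethynyl‑2,3‑dimethylcyclopentanone, carries the C2 methyl cis to the slim alkyne, the thermodynamically favoured arrangement. The cis aryl/methyl relation at C1/C2, disfavoured once the aryl exists, is therefore secured beforehand.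

Key step: step 5

Remark on numbering: target positions use the cyclopentane numbering C1 (quaternary), C2 (CH–CH3), C3 (=CHBr); ketone intermediates are named with the carbonyl as C1, so the quaternary carbon is then C3 and C2 is the same atom in both.

Assumption: the antipode of the chiral NHC ligand in step 1 is the one that gives the (R)‑configured quaternary centre; this would be confirmed on the first batch.

**Step 1**
Reactants: 1 3‑methylcyclopent‑2‑en‑1‑one; 2 ethynyltrimethylsilane
Product: 5 triethyl({(3R)‑3‑methyl‑3‑[1‑(trimethylsilyl)ethenyl]cyclopent‑1‑en‑1‑yl}oxy)silane, via vinylalane 3 (not isolated), via aluminium enolate 4 (not isolated)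
Conditions: 2, i‑Bu2AlH, hexanes–THF, 55 °C; then 1, CuCl2·2H2O (cat.), chiral sulfonate‑bearing imidazolinium salt (NHC precursor, cat.), THF, −78 → −15 °C; then Et3SiOTf, −78 °C → rt
Reagents that add atoms: triethylsilyl trifluoromethanesulfonate, CC[Si](CC)(CC)OS(=O)(=O)C(F)(F)F
Why: Copper‑catalysed enantioselective conjugate addition of a silyl‑substituted vinylaluminium reagent (from hydroalumination of 2, which puts aluminium on the silicon‑bearing carbon) to a β‑substituted cyclopentenone is an established way to vinyl‑bearing quaternary centres, the chiral NHC–copper complex choosing the enone face and so setting C3 as R, and O‑silylation of the aluminium enolate stores the C1–C2 enolate regiochemistry for step 2.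

**Step 2**
Reactants: 5 triethyl({(3R)‑3‑methyl‑3‑[1‑(trimethylsilyl)ethenyl]cyclopent‑1‑en‑1‑yl}oxy)silane
Product: 7 (2S,3R)‑2,3‑dimethyl‑3‑[1‑(trimethylsilyl)ethenyl]cyclopentan‑1‑one, via lithium enolate 6 (not isolated)
Conditions: MeLi, THF, 0 °C → rt; then MeI, −78 → 0 °C
Reagents that add atoms: iodomethane, CI
Why: Methyllithium cleaves the O–Si bond and releases the lithium enolate regiospecifically toward C2 (enolate regeneration from a silyl enol ether), and C‑methylation by SN2 follows, expected mainly anti to the bulky silylvinyl group, which is of no consequence because C2 is reset in step 4.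

**Step 3**
Reactants: 7 (2S,3R)‑2,3‑dimethyl‑3‑[1‑(trimethylsilyl)ethenyl]cyclopentan‑1‑one
Product: 8 (2S,3R)‑3‑(1‑iodoethenyl)‑2,3‑dimethylcyclopentan‑1‑one
Conditions: NIS, (CF3)2CHOH, 0 °C, dark
Reagents that add atoms: N‑iodosuccinimide, O=C1CCC(=O)N1I
Why: Electrophilic iododesilylation of the 2‑silyl‑1‑alkene, helped by the ionising fluorinated alcohol, replaces silicon by iodine at the same carbon and is a standard route to 2‑iodo‑1‑alkenes, while the ketone and both stereocentres are untouched.

**Step 4**
Reactants: 8 (2S,3R)‑3‑(1‑iodoethenyl)‑2,3‑dimethylcyclopentan‑1‑one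
Product: 10 (2R,3R)‑3‑ethynyl‑2,3‑dimethylcyclopentan‑1‑one, via C2‑epimeric alkyne 9 (not isolated)
Conditions: Bu4NF·3H2O, DMF, 60 °C; then K2CO3, MeOH, rt
Reagents that add atoms: none
Why: Fluoride‑induced anti‑dehydroiodination (E2) of the 2‑iodo‑1‑alkene gives the terminal alkyne, and base‑mediated enolisation then equilibrates C2 to the thermodynamic epimer, in which the C2 methyl is trans to the C3 methyl and cis to the rod‑like ethynyl group (the quaternary C3 cannot epimerise), any remaining 9 being separated and resubmitted.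

**Step 5**
Reactants: 10 (2R,3R)‑3‑ethynyl‑2,3‑dimethylcyclopentan‑1‑one; 11 3‑methylfuran
Product: 13 (2R,3R)‑3‑(2‑hydroxy‑4‑methylphenyl)‑2,3‑dimethylcyclopentan‑1‑one, via arene oxide 12 (not isolated)
Conditions: 11 (4 equiv), IPrAuNTf2 (5 mol %; IPr = 1,3‑bis(2,6‑diisopropylphenyl)imidazol‑2‑ylidene), 2,6‑di‑tert‑butylpyridine (10 mol %), CH2Cl2, 4 Å MS, rt
Reagents that add atoms: none
Why: The cationic monovalent gold complex binds the alkyne of 10 and furan C5, the α‑carbon with no methyl neighbour, adds to the internal alkyne carbon; the cyclopropyl gold carbene so formed opens with cleavage of the O–C5 bond to a dienal gold carbene, whose aldehyde oxygen (the furan oxygen, still on furan C2) adds to the carbene carbon, the former terminal alkyne carbon. Loss of gold gives an oxepine, which closes by thermal disrotatory 6π electrocyclisation to arene oxide 12 (this six‑membered closure makes the second arene C–C bond, terminal alkyne carbon to furan C2), and epoxide opening with aromatisation leaves the oxygen on the former terminal alkyne carbon. The closest known reaction type is the intermolecular gold‑catalysed furan–alkyne phenol synthesis, applied here to an alkyne on a quaternary carbon. No stereocentre is created: C3 is quaternary, and C2, now cis to an aryl group and so in its less stable configuration, is protected by the absence of base and by the hindered pyridine that buffers traces of acid. The step needs Markovnikov attack on the alkyne, given by the alkyl substituent, and attack through furan C5 and not through the more electron‑rich but methyl‑flanked C2, for which the steric demand of the quaternary propargylic carbon is relied on. Excess furan and molecular sieves disfavour alkyne hydration.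

**Step 6**
Reactants: 13 (2R,3R)‑3‑(2‑hydroxy‑4‑methylphenyl)‑2,3‑dimethylcyclopentan‑1‑one
Product: 15 4‑bromo‑2‑[(1R,2R)‑1,2‑dimethyl‑3‑oxocyclopentyl]‑5‑methylphenyl acetate, via bromophenol 14 (not isolated)
Conditions: NBS, MeCN, 0 °C; then Ac2O, pyridine, DMAP (cat.), 0 °C → rt
Reagents that add atoms: N‑bromosuccinimide, O=C1CCC(=O)N1Br; acetic anhydride, CC(=O)OC(C)=O
Why: Electrophilic aromatic bromination with NBS in acetonitrile should go para to the hydroxyl (the only free ortho position is flanked by OH and CH3) under neutral conditions that spare the epimerisable C2, and DMAP‑catalysed O‑acetylation in the same flask masks the phenol, which would otherwise be phosphorylated by the phosphite/CBr4 system of step 7.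

**Step 7**
Reactants: 15 4‑bromo‑2‑[(1R,2R)‑1,2‑dimethyl‑3‑oxocyclopentyl]‑5‑methylphenyl acetate
Product: 16 4‑bromo‑2‑[(1R,2R)‑3‑(dibromomethylidene)‑1,2‑dimethylcyclopentyl]‑5‑methylphenyl acetate
Conditions: CBr4, P(Oi‑Pr)3, CH2Cl2, 0 °C → rt
Reagents that add atoms: tetrabromomethane, BrC(Br)(Br)Br
Why: Ramirez‑type dibromo‑olefination in its triisopropyl phosphite variant, developed for ketones, proceeds through a dibromomethylene phosphorane formed in the flask that adds to the carbonyl and collapses in Wittig fashion; the reagent is only weakly basic, so C2 should not enolise, and after this step C2 is no longer α to a carbonyl.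

**Step 8**
Reactants: 16 4‑bromo‑2‑[(1R,2R)‑3‑(dibromomethylidene)‑1,2‑dimethylcyclopentyl]‑5‑methylphenyl acetate
Product: 18 4‑bromo‑2‑[(1R,2R,3Z)‑3‑(bromomethylidene)‑1,2‑dimethylcyclopentyl]‑5‑methylphenol, via aryl acetate 17 (not isolated)
Conditions: Pd(PPh3)4 (5 mol %), Bu3SnH (1.1 equiv), toluene, rt; then K2CO3, MeOH, rt
Reagents that add atoms: none
Why: In this palladium‑catalysed hydrogenolysis of a 1,1‑dibromoalkene with a tin hydride, zerovalent palladium should insert into the less hindered C–Br bond, the one syn to the ring CH2 (C4) and away from the C2 methyl, and hydride replaces it with retention, leaving bromine syn to C2 as the (Z)‑alkene requires, while the electron‑rich aryl bromide is inert at room temperature and methanolysis of the acetate then frees the phenol.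

**Compound list**
1 | 3‑methylcyclopent‑2‑en‑1‑one | CC1=CC(=O)CC1 | starting material
2 | ethynyltrimethylsilane | C#C[Si](C)(C)C | starting material
3 | diisobutyl[1‑(trimethylsilyl)ethenyl]alane (formed in the flask) | C=C([Si](C)(C)C)[Al](CC(C)C)CC(C)C | intermediate
4 | diisobutyl({(3R)‑3‑methyl‑3‑[1‑(trimethylsilyl)ethenyl]cyclopent‑1‑en‑1‑yl}oxy)alane (formed in the flask) | C=C([Si](C)(C)C)[C@]1(C)CCC(O[Al](CC(C)C)CC(C)C)=C1 | intermediate
5 | triethyl({(3R)‑3‑methyl‑3‑[1‑(trimethylsilyl)ethenyl]cyclopent‑1‑en‑1‑yl}oxy)silane | C=C([Si](C)(C)C)[C@]1(C)CCC(O[Si](CC)(CC)CC)=C1 | intermediate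
6 | lithium (3R)‑3‑methyl‑3‑[1‑(trimethylsilyl)ethenyl]cyclopent‑1‑en‑1‑olate (formed in the flask) | C=C([Si](C)(C)C)[C@]1(C)CCC(O[Li])=C1 | intermediate
7 | (2S,3R)‑2,3‑dimethyl‑3‑[1‑(trimethylsilyl)ethenyl]cyclopentan‑1‑one (C2 methyl trans to the silylvinyl group) | C=C([Si](C)(C)C)[C@]1(C)CCC(=O)[C@H]1C | intermediate
8 | (2S,3R)‑3‑(1‑iodoethenyl)‑2,3‑dimethylcyclopentan‑1‑one | C=C(I)[C@]1(C)CCC(=O)[C@H]1C | intermediate
9 | (2S,3R)‑3‑ethynyl‑2,3‑dimethylcyclopentan‑1‑one (C2 methyl trans to ethynyl; formed in the flask) | C#C[C@]1(C)CCC(=O)[C@H]1C | intermediate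
10 | (2R,3R)‑3‑ethynyl‑2,3‑dimethylcyclopentan‑1‑one (C2 methyl cis to ethynyl, trans to the C3 methyl) | C#C[C@]1(C)CCC(=O)[C@@H]1C | intermediate
11 | 3‑methylfuran | Cc1ccoc1 | starting material
12 | (2R,3R)‑2,3‑dimethyl‑3‑(5‑methyl‑7‑oxabicyclo[4.1.0]hepta‑2,4‑dien‑2‑yl)cyclopentan‑1‑one (arene oxide; epoxide carbons unassigned; formed in the flask) | CC1=CC=C([C@]2(C)CCC(=O)[C@@H]2C)C3OC13 | intermediate
13 | (2R,3R)‑3‑(2‑hydroxy‑4‑methylphenyl)‑2,3‑dimethylcyclopentan‑1‑one (C2 methyl cis to aryl) | Cc1ccc([C@]2(C)CCC(=O)[C@@H]2C)c(O)c1 | intermediate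
14 | (2R,3R)‑3‑(5‑bromo‑2‑hydroxy‑4‑methylphenyl)‑2,3‑dimethylcyclopentan‑1‑one (formed in the flask) | Cc1cc(O)c([C@]2(C)CCC(=O)[C@@H]2C)cc1Br | intermediate
15 | 4‑bromo‑2‑[(1R,2R)‑1,2‑dimethyl‑3‑oxocyclopentyl]‑5‑methylphenyl acetate | Cc1cc(OC(C)=O)c([C@]2(C)CCC(=O)[C@@H]2C)cc1Br | intermediate
16 | 4‑bromo‑2‑[(1R,2R)‑3‑(dibromomethylidene)‑1,2‑dimethylcyclopentyl]‑5‑methylphenyl acetate | Cc1cc(OC(C)=O)c([C@]2(C)CCC(=C(Br)Br)[C@@H]2C)cc1Br | intermediate
17 | 4‑bromo‑2‑[(1R,2R,3Z)‑3‑(bromomethylidene)‑1,2‑dimethylcyclopentyl]‑5‑methylphenyl acetate (formed in the flask) | Cc1cc(OC(C)=O)c([C@]2(C)CC/C(=C/Br)[C@@H]2C)cc1Br | intermediate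
18 | 4‑bromo‑2‑[(1R,2R,3Z)‑3‑(bromomethylidene)‑1,2‑dimethylcyclopentyl]‑5‑methylphenol | Cc1cc(O)c([C@]2(C)CC/C(=C/Br)[C@@H]2C)cc1Br | target

**Totals.** Total step count: 8. Longest linear sequence: 8 steps (from 1).

**Steps most likely to fail**

1. Step 5. The furan may react through its methyl‑flanked α‑carbon, or the vinyl–gold intermediate may be protonated to a 2‑alkenylfuran before the carbene forms, and the acid‑sensitive C2 centre may drift. The fallback sets out from 1 and returns at 13; it brings the arene in ready‑made and sets the C2 methyl by hydrogenation. Commercial 2‑bromo‑5‑methylphenol is benzylated (BnBr, K2CO3, DMF) to 2‑(benzyloxy)‑1‑bromo‑4‑methylbenzene F1. Bromine–lithium exchange (n‑BuLi, Et2O, −78 °C) and Me2AlCl give [2‑(benzyloxy)‑4‑methylphenyl]dimethylalane F2. F2 is added to enone 1 under the copper–NHC catalysis of step 1 (enantioselective conjugate addition of arylaluminium reagents to β‑substituted cyclopentenones, with the ligand antipode that gives the R centre), and the enolate is trapped with Et3SiOTf as silyl enol ether F3. Eschenmoser's salt (CH2Cl2, rt) converts F3 into Mannich base F4, MeI gives ammonium iodide F5, and DBU eliminates trimethylamine to the 2‑methylidene ketone F6. Hydrogenation (H2, Pd/C, EtOAc) should deliver hydrogen to the exocyclic alkene from the face opposite the aryl group, which puts the new C2 methyl cis to the aryl, and it cleaves the benzyl ether in the same operation to give 13.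

2. Step 8. Oxidative addition at the fully substituted dibromoalkene may be slow and may not distinguish the two C–Br bonds well enough, so that the (E)‑bromide and the fully debrominated alkene appear. The fallback sets out from 15 and returns at 18, bypassing 16. A boron–Wittig reaction of ketone 15 with lithiated bis(pinacolato)borylmethane (CH2(Bpin)2, lithium 2,2,6,6‑tetramethylpiperidide, THF, −78 °C) should give the (E)‑alkenyl pinacolboronate F7, with boron on the less hindered C4 side. Br2 (CH2Cl2, −78 °C) followed by NaOMe/MeOH replaces boron by bromine with inversion of the alkene geometry (anti addition, then anti elimination), which places bromine syn to C2. The methoxide also removes the acetate, so 18 is obtained directly.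

3. Step 1. Hydroalumination may leave aluminium hydride that reduces the enone, and the vinyl transfer may not reach sufficient facial selectivity. The fallback sets out from 2 and returns at 10; the alkyne is installed first and the methyl group is the one transferred. Lithiated 2 (n‑BuLi, THF, −78 °C) is added to commercial 3‑ethoxycyclopent‑2‑en‑1‑one, and acidic work‑up (aqueous HCl) gives by Stork–Danheiser transposition 3‑[(trimethylsilyl)ethynyl]cyclopent‑2‑en‑1‑one F8. Copper‑catalysed enantioselective 1,4‑addition of MeMgBr (Cu(OTf)2, chiral imidazolinium NHC precursor, Et2O, −30 °C) is a reaction type known to be 1,4‑selective on cyclic enynones and to give alkynyl‑bearing quaternary centres. With Me3SiCl/Et3N trapping it gives silyl enol ether F9. MeLi then MeI gives (2R,3R)‑2,3‑dimethyl‑3‑[(trimethylsilyl)ethynyl]cyclopentan‑1‑one F10, the methyl entering on the face of the slim alkyne. K2CO3/MeOH removes the alkynyl silyl group and equilibrates C2, giving 10.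

**Further compounds**
F1 | step 5 | 2‑(benzyloxy)‑1‑bromo‑4‑methylbenzene | Cc1ccc(Br)c(OCc2ccccc2)c1
F2 | step 5 | [2‑(benzyloxy)‑4‑methylphenyl]dimethylalane | Cc1ccc([Al](C)C)c(OCc2ccccc2)c1
F3 | step 5 | ({(3R)‑3‑[2‑(benzyloxy)‑4‑methylphenyl]‑3‑methylcyclopent‑1‑en‑1‑yl}oxy)triethylsilane | Cc1ccc([C@]2(C)CCC(O[Si](CC)(CC)CC)=C2)c(OCc3ccccc3)c1
F4 | step 5 | (2R,3R)‑3‑[2‑(benzyloxy)‑4‑methylphenyl]‑2‑[(dimethylamino)methyl]‑3‑methylcyclopentan‑1‑one (aminomethyl trans to aryl) | Cc1ccc([C@]2(C)CCC(=O)[C@H]2CN(C)C)c(OCc3ccccc3)c1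
F5 | step 5 | N‑methyl ammonium iodide of F4 (trimethylammoniomethyl group at C2, ring stereocentres as in F4) | Cc1ccc([C@]2(C)CCC(=O)[C@H]2C[N+](C)(C)C)c(OCc3ccccc3)c1.[I-]
F6 | step 5 | (3S)‑3‑[2‑(benzyloxy)‑4‑methylphenyl]‑3‑methyl‑2‑methylidenecyclopentan‑1‑one | Cc1ccc([C@]2(C)CCC(=O)C2=C)c(OCc3ccccc3)c1
F7 | step 8 | (E)‑alkenyl pinacolboronate from 15: 4‑bromo‑5‑methyl‑2‑{1,2‑dimethyl‑3‑[(4,4,5,5‑tetramethyl‑1,3,2‑dioxaborolan‑2‑yl)methylidene]cyclopentyl}phenyl acetate, boron syn to ring C4, ring stereocentres as in 15 | Cc1cc(OC(C)=O)c([C@]2(C)CC/C(=C\B3OC(C)(C)C(C)(C)O3)[C@@H]2C)cc1Br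
F8 | step 1 | 3‑[(trimethylsilyl)ethynyl]cyclopent‑2‑en‑1‑one | C[Si](C)(C)C#CC1=CC(=O)CC1
F9 | step 1 | trimethyl({(3R)‑3‑methyl‑3‑[(trimethylsilyl)ethynyl]cyclopent‑1‑en‑1‑yl}oxy)silane | C[Si](C)(C)C#C[C@]1(C)CCC(O[Si](C)(C)C)=C1
F10 | step 1 | (2R,3R)‑2,3‑dimethyl‑3‑[(trimethylsilyl)ethynyl]cyclopentan‑1‑one | C[Si](C)(C)C#C[C@]1(C)CCC(=O)[C@@H]1C
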